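I start from the slope.

| flask | Q | D | J | remark | time |
|---|---|---|---|---|---|
| theta | 2 M | 10 mM | 8 mM | run made earlier |  |
| gamma | 2 M | 10 mM | 24 mM | run made earlier |  |
| east | 2.0 M | 10 mM | 12 mM |  | 30 min |
| south-east | 2.0 M | 6.0 mM | 12 mM |  | 30 min |

| run | time / min | G / % | Q / % |
|---|---|---|---|
| theta | 2.50 | 12.6 | 86.3 |
| theta | 6.00 | 32.5 | 67.7 |
| theta | 12.0 | 55.4 | 43.7 |
| theta | 20.0 | 75.1 | 25.1 |
| gamma | 1.33 | 4.6 | 95.7 |
| gamma | 3.00 | 11.2 | 88.4 |
| gamma | 8.00 | 29.5 | 69.5 |
| gamma | 20.0 | 59.6 | 39.9 |

(scatter of a reading: 0.5 percentage points)

- the average divides the monomer in chains by the number of chains begun, living and dead together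
- on the list of suspects stand: D + J -> E; D -> X; Q + D -> Z + G; Q + Z -> G + Z
- the earlier runs do not show the number of chains; that part of a forecast is a guess
- no earlier run changes the charge of D; that part of a forecast is a guess

- which of the two ends with the longer chains by the average number of monomer units in a chain (chains begun, living or dead) ("neither" if they lie within 10%) (east / south-east / neither)
- average number of monomer units in a chain (chains begun, living or dead) at the end, east
- average number of monomer units in a chain (chains begun, living or dead) at the end, south-east

After the lag, ln of the Q fraction falls on a straight line in both runs, which is pseudo-first-order loss of Q. I read the slope as a measure of the living chains: 0.0709 min⁻¹ in theta and 0.0468 min⁻¹ in gamma, a ratio of 1.51.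

D can begin a chain with Q or be taken by J. Dividing the first rate by the second removes time and leaves a selectivity factor, H/J, with Q and J held at their charges. I call H the even-split amount, the amount of J that would share D equally with Q, so the fraction of D that begins chains is H/(H+J). The ratio of the slopes gives H = 23.1 mM.

That fraction is 74.3% in theta and 65.8% in east. Going from theta to east, J multiplies the slope by 0.886, giving 0.0628 min⁻¹. South-east has a further factor of 0.600 from its D, a guess because no earlier run changes D, giving 0.0377 min⁻¹. Accumulated over 30 min, these slopes leave 15.2% of the Q in east and 32.3% in south-east.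

Q used divided by chains begun then gives me 258 for east and 343 for south-east, which is longer.

The forecast reads the runs as “J competing with Q for D, and J being consumed as it does so”. It gives 255 for east and 340 for south-east, and names south-east; both lengths stand slightly below mine.

The flasks give 258 for east and 345 for south-east, so south-east ends longer.

    D + J → E (k = 69.1 M⁻¹ min⁻¹)
    D → X (k = 0.0153 min⁻¹)
    Q + D → Z + G (k = 0.693 M⁻¹ min⁻¹)
    Q + Z → G + Z, rate k4*[Z]*[Q] (k = 9.55 M⁻¹ min⁻¹)

The neighbouring flask is south-east with J at 0.0030 M. With the same H, its fraction is 88.5% and its slope 0.0507 min⁻¹, which leaves 21.8% of the Q and gives a length of 294. That neighbouring flask ends with 23.0% of its Q left and 294 units in a chain, shorter than in south-east.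

The numbers in the tables are calculated on assumed constants.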